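The target is cut back to 1-heneicosyl-3,5-dimethoxybenzene. The phenol oxygen goes in last (bromination beside the chain, then Br → Li → B → OH), so the ring stays a symmetric 3,5-dimethoxyphenyl group until then.
1-Heneicosyl-3,5-dimethoxybenzene comes from 1-(3,5-dimethoxyphenyl)heneicosane-1,9-dione. Both C=O groups are temporary and leave together in one Wolff–Kishner reduction.
Key disconnection, side-chain C6–C7: the dione comes from 1-(3,5-dimethoxyphenyl)cyclohexan-1-ol (C14) and pentadec-1-en-3-one (C15). A photocatalytic ring opening (β-scission) followed by Giese addition joins them and assembles all 29 carbons of the target.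
Enabling feature: chain atoms C1–C6 are an unbranched six-carbon run ending at the arene, so one extra C1–C6 bond folds them into a cyclohexane ring. With the O–H and the oxidisable 3,5-dimethoxyphenyl ring both on C1, an alkoxyl radical breaks exactly that bond and leaves the radical on C6.
Rings: none is built. The benzene ring and the temporary cyclohexane ring are bought, joined in step 1, and the cyclohexane ring is opened in step 4.

Key step: step 4

Assumption: the side chain is numbered C1 (benzylic carbon) to C21. The target has no stereocentre, and alcohol 7 is used as the racemate because its only stereocentre is erased in step 3.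

Step 1
Reactants: 1 1-bromo-3,5-dimethoxybenzene; 2 cyclohexanone
Product: 4 1-(3,5-dimethoxyphenyl)cyclohexan-1-ol, via 3,5-dimethoxyphenyllithium 3 (not isolated)
Conditions: n-BuLi (1.05 equiv), THF, −78 °C; then 2, −78 °C → rt; H2O
Reagents that add atoms: n-butyllithium, [Li]CCCC (lithium, held only in intermediate 3)
Why: Bromine–lithium exchange outruns ring deprotonation at −78 °C, and the aryllithium then adds 1,2 to the ketone (organolithium carbonyl addition); the carbinol carbon carries two identical ring arms, so no stereocentre arises.

Step 2
Reactants: 5 dodecylmagnesium bromide; 6 acrolein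
Product: 7 (±)-pentadec-1-en-3-ol
Conditions: 5 (1.0 M in Et2O), 6, THF, −78 → 0 °C; H2O
Reagents that add atoms: none
Why: A copper-free Grignard reagent adds 1,2 rather than 1,4 to acrolein (Grignard addition), and the new carbinol centre forms as the racemate, which does not matter because step 3 removes it.

Step 3
Reactants: 7 (±)-pentadec-1-en-3-ol
Product: 8 pentadec-1-en-3-one
Conditions: IBX (1.5 equiv), EtOAc, 75 °C; filtration, short silica plug, used at once
Reagents that add atoms: none
Why: IBX oxidation of a secondary allylic alcohol runs under neutral, heterogeneous conditions, and the purely filtrative work-up spares the polymerisable vinyl ketone from nucleophiles and base.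

Step 4
Reactants: 4 1-(3,5-dimethoxyphenyl)cyclohexan-1-ol; 8 pentadec-1-en-3-one
Product: 12 1-(3,5-dimethoxyphenyl)heneicosane-1,9-dione, via alkoxyl radical 9 (not isolated), via 6-aryl-6-oxohexyl radical 10 (not isolated), via alpha-keto radical 11 (not isolated)
Conditions: [Ir(dF(CF3)ppy)2(5,5′-d(CF3)bpy)]PF6 (2 mol %), 2,4,6-collidine, 8 (2.5 equiv), CH2Cl2 (0.2 M in 4), degassed, blue LEDs, 25 °C
Reagents that add atoms: none
Why: The excited iridium(III) complex oxidises the 3,5-dimethoxyphenyl ring of 4 to its radical cation, and collidine, hydrogen-bonded to the tertiary O–H on the same carbon, takes the proton while an electron passes from oxygen to the ring (proton-coupled electron transfer), which gives alkoxyl radical 9. β-Scission of one of the two symmetry-equivalent ring bonds at the carbinol carbon is driven by the conjugated aryl ketone that forms and puts the unpaired electron on the primary carbon of 10, the future C6, while loss of the aryl group does not compete because it would give an aryl radical. The nucleophilic radical 10 adds to the unsubstituted CH2 end of the electron-poor alkene 8 (Giese addition, new bond C6–C7), and alpha-keto radical 11 is reduced by iridium(II) and protonated by collidinium, so the cycle is redox-neutral and every atom of 4 and 8 ends up in 12. The closest known reaction type is the photocatalytic ring opening of 1-arylcycloalkanols and other cycloalkanols through alkoxyl radicals, with capture of the distal radical by electron-poor alkenes. No ring is closed (one is opened) and no stereocentre is formed. Radical 10 must be captured faster than it re-closes or undergoes a 1,5-hydrogen shift from C2, which the excess and concentration of the very reactive vinyl ketone secure, and 4 must be oxidised in preference to 12, which holds because the acyl group makes the ring of 12 harder to oxidise; the phenol oxygen is left out on purpose, since a 1,2,4-trioxygenated ring would give a radical cation too stabilised to activate the O–H bond.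

Step 5
Reactants: 12 1-(3,5-dimethoxyphenyl)heneicosane-1,9-dione
Product: 14 1-heneicosyl-3,5-dimethoxybenzene, via bis-hydrazone 13 (not isolated)
Conditions: N2H4·H2O (excess), KOH, diethylene glycol, 130 °C, then 200 °C (water distilled off), N2
Reagents that add atoms: hydrazine hydrate, NN.O (nitrogen, held only in intermediate 13)
Why: The Wolff–Kishner reduction (Huang-Minlon modification) turns both the aryl ketone and the dialkyl ketone into CH2 through their hydrazones in one operation, and the only other groups, two aryl methyl ethers, are of a kind routinely carried through it.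

Step 6
Reactants: 14 1-heneicosyl-3,5-dimethoxybenzene
Product: 15 2-bromo-1-heneicosyl-3,5-dimethoxybenzene
Conditions: NBS (1.0 equiv), CH2Cl2, 0 °C → rt, dark
Reagents that add atoms: N-bromosuccinimide, O=C1CCC(=O)N1Br
Why: Electrophilic aromatic bromination should take the position para to one methoxy group and ortho to the other, next to the chain (two such positions, equivalent by symmetry), rather than the more crowded site between the two methoxy groups, and working in the dark suppresses benzylic bromination.

Step 7
Reactants: 15 2-bromo-1-heneicosyl-3,5-dimethoxybenzene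
Product: 18 6-n-heneicosyl-2,4-dimethoxyphenol, via aryllithium 16 (not isolated), via lithium aryltrimethoxyborate 17 (not isolated)
Conditions: n-BuLi (1.1 equiv), THF (dilute), −78 °C; B(OMe)3, −78 °C → rt; AcOH, 30 % H2O2, 0 °C → rt, under argon
Reagents that add atoms: hydrogen peroxide, OO (the phenol oxygen of 18); n-butyllithium, [Li]CCCC (lithium, only in 16 and 17); trimethyl borate, COB(OC)OC (only in 17)
Why: Bromine–lithium exchange, borylation and peroxide oxidation (1,2-shift of the aryl group from boron to oxygen) amount to an ipso replacement, so the hydroxyl group lands exactly where the bromine stood, and the weakly acidic medium limits over-oxidation of the electron-rich phenol.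

Compound list
1 | 1-bromo-3,5-dimethoxybenzene | COc1cc(Br)cc(OC)c1 | starting material
2 | cyclohexanone | O=C1CCCCC1 | starting material
3 | 3,5-dimethoxyphenyllithium | [Li]c1cc(OC)cc(OC)c1 | intermediate
4 | 1-(3,5-dimethoxyphenyl)cyclohexan-1-ol | COc1cc(OC)cc(c1)C1(O)CCCCC1 | intermediate
5 | dodecylmagnesium bromide | CCCCCCCCCCCC[Mg]Br | starting material
6 | acrolein (prop-2-enal) | C=CC=O | starting material
7 | (±)-pentadec-1-en-3-ol (racemate) | C=CC(O)CCCCCCCCCCCC | intermediate
8 | pentadec-1-en-3-one (dodecyl vinyl ketone) | C=CC(=O)CCCCCCCCCCCC | intermediate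
9 | 1-(3,5-dimethoxyphenyl)cyclohexyloxyl radical | COc1cc(OC)cc(c1)C1([O])CCCCC1 | intermediate
10 | 6-(3,5-dimethoxyphenyl)-6-oxohexyl radical | [CH2]CCCCC(=O)c1cc(OC)cc(OC)c1 | intermediate
11 | 1-(3,5-dimethoxyphenyl)-1,9-dioxoheneicosan-8-yl radical | CCCCCCCCCCCCC(=O)[CH]CCCCCCC(=O)c1cc(OC)cc(OC)c1 | intermediate
12 | 1-(3,5-dimethoxyphenyl)heneicosane-1,9-dione | CCCCCCCCCCCCC(=O)CCCCCCCC(=O)c1cc(OC)cc(OC)c1 | intermediate
13 | bis-hydrazone of 12 (C=N geometry not defined) | CCCCCCCCCCCCC(=NN)CCCCCCCC(=NN)c1cc(OC)cc(OC)c1 | intermediate
14 | 1-heneicosyl-3,5-dimethoxybenzene | CCCCCCCCCCCCCCCCCCCCCc1cc(OC)cc(OC)c1 | intermediate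
15 | 2-bromo-1-heneicosyl-3,5-dimethoxybenzene | CCCCCCCCCCCCCCCCCCCCCc1cc(OC)cc(OC)c1Br | intermediate
16 | (2-heneicosyl-4,6-dimethoxyphenyl)lithium | CCCCCCCCCCCCCCCCCCCCCc1cc(OC)cc(OC)c1[Li] | intermediate
17 | lithium (2-heneicosyl-4,6-dimethoxyphenyl)trimethoxyborate | [Li+].CCCCCCCCCCCCCCCCCCCCCc1cc(OC)cc(OC)c1[B-](OC)(OC)OC | intermediate
18 | 6-n-heneicosyl-2,4-dimethoxyphenol | CCCCCCCCCCCCCCCCCCCCCc1cc(OC)cc(OC)c1O | target

Total step count: 7. Longest linear sequence: 6 (steps 2, 3, 4, 5, 6, 7).

Steps most likely to fail

Step 4. Back electron transfer and the slow, reversible opening of the unstrained six-membered ring may outpace productive capture, and the vinyl ketone may oligomerise under irradiation. The fallback replaces the radical ring opening by ionic ring cleavage and olefination at the same C6–C7 junction. It sets out from 4 and comes back to the route at 14.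
- Acid-catalysed dehydration of 4 (cat. p-TsOH, toluene, water separator) should give 1-(cyclohex-1-en-1-yl)-3,5-dimethoxybenzene F1.
- Ozonolysis with Me2S work-up (or OsO4/NaIO4) should cleave the ring alkene to 6-(3,5-dimethoxyphenyl)-6-oxohexanal F2.
- 1-Bromopentadecane and PPh3 should give pentadecyl(triphenyl)phosphonium bromide F3.
- The ylide of F3 (NaHMDS, THF, −78 °C) should attack the aldehyde of F2 in preference to the aryl ketone in a Wittig reaction and give (Z)-1-(3,5-dimethoxyphenyl)heneicos-6-en-1-one F4.
- Hydrogenation over Pd/C in AcOH with a trace of HClO4 should saturate the alkene and hydrogenolyse the benzylic ketone to give 14.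

Step 7. The waxy bromide may precipitate at −78 °C and leave the exchange incomplete, the hindered aryllithium may be protonated before borylation, and the very electron-rich phenol may be over-oxidised during the peroxide treatment. The fallback replaces metalation by formylation and oxygen insertion. It sets out from 14 (so bromide 15 is not needed) and comes back at 18.
- Vilsmeier–Haack formylation (POCl3, DMF) should take the same ring position as the bromination and give 2-heneicosyl-4,6-dimethoxybenzaldehyde F5.
- Baeyer–Villiger oxidation with mCPBA, in which the electron-rich aryl group migrates, should give 2-heneicosyl-4,6-dimethoxyphenyl formate F6.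
- Methanolysis (cat. K2CO3, MeOH/THF, argon) should release 18.

Step 5. Hot alkali may partly cleave the aryl methyl ethers, azine formation may compete, and the reduction may stall at one of the two hydrazones. The fallback is a Mozingo reduction in place of the hydrazone route. It sets out from 12 and comes back at 14.
- Ethane-1,2-dithiol with BF3·OEt2 in CH2Cl2 should convert both ketones into the bis(1,3-dithiolane) of 12 F7.
- Raney nickel in refluxing EtOH should desulfurise both positions to give 14.

Further compounds
F1 | step 4 | 1-(cyclohex-1-en-1-yl)-3,5-dimethoxybenzene | COc1cc(OC)cc(c1)C1=CCCCC1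
F2 | step 4 | 6-(3,5-dimethoxyphenyl)-6-oxohexanal | O=CCCCCC(=O)c1cc(OC)cc(OC)c1
F3 | step 4 | pentadecyl(triphenyl)phosphonium bromide | CCCCCCCCCCCCCCC[P+](c1ccccc1)(c1ccccc1)c1ccccc1.[Br-]
F4 | step 4 | (Z)-1-(3,5-dimethoxyphenyl)heneicos-6-en-1-one | CCCCCCCCCCCCCC/C=C\CCCCC(=O)c1cc(OC)cc(OC)c1
F5 | step 7 | 2-heneicosyl-4,6-dimethoxybenzaldehyde | CCCCCCCCCCCCCCCCCCCCCc1cc(OC)cc(OC)c1C=O
F6 | step 7 | 2-heneicosyl-4,6-dimethoxyphenyl formate | CCCCCCCCCCCCCCCCCCCCCc1cc(OC)cc(OC)c1OC=O
F7 | step 5 | bis(1,3-dithiolane) of 12 | CCCCCCCCCCCCC1(SCCS1)CCCCCCCC1(SCCS1)c1cc(OC)cc(OC)c1
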